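Everything rests on cutting ring C at two bonds, C13–C14 and C8–C9. Ring C (C8, C9, C11–C14) is fused to the δ-lactone C7(=O)–O–C20–C10–C9–C8, so the lactone ester is a ready-made tether between a butadienyl group on the quaternary C10 of ring A and a 2-substituted acrylate. One intramolecular Diels–Alder reaction of this dienyl acrylate closes ring C and the lactone together and sets the quaternary C8 and C9 under the control of C10. The acrylate already carries C15 as a silyl ether and an alkyne, so a later ketyl–alkyne cyclisation onto a C13 ketone closes ring D with the 13-hydroxyl and 16-methylene groups.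

Key step: step 11

Remark: atoms are numbered as in ent-kaurane (C6 = aldehyde carbon, C7 = lactone carbonyl, C20 = lactone CH2); the C1 carbinol of 22–27 is drawn as the expected major epimer, and either epimer converges on 28 in step 18.

Step 1
Reactants: 1 4,4-dimethylcyclohexa-2,5-dien-1-one; 2 potassium vinyltrifluoroborate
Product: 3 (R)-4,4-dimethyl-5-vinylcyclohex-2-en-1-one
Conditions: [Rh(cod)2]BF4 (3 mol %), (R)-BINAP (3.3 mol %), PhMe/H2O 10:1, 100 °C
Reagents that add atoms: none
Why: Rhodium-catalysed asymmetric conjugate addition (Hayashi–Miyaura reaction) desymmetrises the prochiral dienone, the (R)-BINAP–rhodium vinyl species adding to one enantiotopic face of a β-carbon to set C5 (sense chosen by analogy with cyclohexenone), and the product enone, no longer cross-conjugated, should react more slowly than 1.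

Step 2
Reactants: 3 (R)-4,4-dimethyl-5-vinylcyclohex-2-en-1-one
Product: 5 (S)-5-(dimethoxymethyl)-4,4-dimethylcyclohex-2-en-1-one, via aldehyde 4 (not isolated)
Conditions: O3, CH2Cl2/MeOH, −78 °C (Sudan Red 7B end point); Me2S, −78 °C to rt; then HC(OMe)3, PPTS, rt
Reagents that add atoms: ozone [O-][O+]=O (oxygen of 4); trimethyl orthoformate COC(OC)OC (the two methoxy groups of 5)
Why: Ozonolysis is selective for the isolated vinyl group over the electron-poor conjugated C2=C3 bond, and acetalisation in the same flask masks the α-branched aldehyde before its only stereocentre can enolise.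

Step 3
Reactants: 5 (S)-5-(dimethoxymethyl)-4,4-dimethylcyclohex-2-en-1-one; 6 (triisopropylsilyloxy)methyl chloride
Product: 8 (5S,6R)-5-(dimethoxymethyl)-4,4-dimethyl-6-[(triisopropylsilyloxy)methyl]cyclohex-2-en-1-one, via lithium dienolate 7 (not isolated)
Conditions: LDA, THF, −78 °C; then 6, −78 to −30 °C
Reagents that add atoms: none
Why: Enolate alkylation with an α-chloro ether: deprotonation is possible only at C10 (C2 is vinylic, C4 quaternary) and C-alkylation introduces C20 in protected form, trans to the acetal; this centre is re-enolised in step 4, so its configuration does not matter.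

Step 4
Reactants: 8 (5S,6R)-5-(dimethoxymethyl)-4,4-dimethyl-6-[(triisopropylsilyloxy)methyl]cyclohex-2-en-1-one; 9 (E)-but-2-enal
Product: 12 allylic methyl carbonate of the crotonaldehyde aldol at C10 (carbinol carbon as epimer mixture), via lithium enolate 10 (not isolated), via lithium aldolate 11 (not isolated)
Conditions: LDA, THF, −78 °C; 9, −78 °C; then ClCO2Me, −78 to −20 °C
Reagents that add atoms: methyl chloroformate COC(Cl)=O
Why: Aldol addition of the tetrasubstituted lithium enolate to the aldehyde carbon should occur anti to the pseudoaxial dimethoxymethyl group on C5, setting the quaternary C10 with C9 trans and C20 cis to C6, and O-acylation of the aldolate at −78 °C blocks retro-aldol cleavage.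

Step 5
Reactants: 12 allylic methyl carbonate
Product: 13 (5R,6S)-6-[(1E)-buta-1,3-dien-1-yl]-5-(dimethoxymethyl)-4,4-dimethyl-6-[(triisopropylsilyloxy)methyl]cyclohex-2-en-1-one
Conditions: Pd(PPh3)4 (5 mol %), Et3N, 1,4-dioxane, 90 °C
Reagents that add atoms: none
Why: Palladium-catalysed elimination of an allylic carbonate (Tsuji–Trost-type ionisation to the π-allyl complex, then β-hydride elimination from the terminal methyl group, the only neighbouring position that carries hydrogen) should give the (E)-1,3-diene.

Step 6
Reactants: 13 silyl-protected dienyl ketone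
Product: 14 (5R,6S)-6-[(1E)-buta-1,3-dien-1-yl]-5-(dimethoxymethyl)-6-(hydroxymethyl)-4,4-dimethylcyclohex-2-en-1-one
Conditions: TBAF, AcOH (1:1), THF, 0 °C to rt
Reagents that add atoms: none
Why: Fluoride-induced desilylation of the primary silyl ether, buffered with acetic acid so that the β-hydroxy ketone does not lose formaldehyde by retro-aldol reaction and the acetal stays intact.

Step 7
Reactants: 15 3-(trimethylsilyl)prop-2-ynal; 16 1,1,1,3,3,3-hexafluoropropan-2-yl acrylate
Product: 17 1,1,1,3,3,3-hexafluoropropan-2-yl (S)-3-hydroxy-2-methylidene-5-(trimethylsilyl)pent-4-ynoate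
Conditions: β-isocupreidine (10 mol %), DMF, −55 °C
Reagents that add atoms: none
Why: Morita–Baylis–Hillman reaction of the activated acrylate under β-isocupreidine catalysis, whose quinuclidine nitrogen and phenol hydroxyl organise the aldol and proton-transfer steps and set the carbinol centre (later C15) in the sense known for aldehydes in general; it is (S) here only because the silylalkyne outranks the acrylate carbon.

Step 8
Reactants: 17 hexafluoroisopropyl (S)-3-hydroxy-2-methylidene-5-(trimethylsilyl)pent-4-ynoate
Product: 18 1,1,1,3,3,3-hexafluoropropan-2-yl (S)-3-[(tert-butyldimethylsilyl)oxy]-2-methylidene-5-(trimethylsilyl)pent-4-ynoate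
Conditions: 2,6-lutidine, CH2Cl2, −78 °C
Reagents that add atoms: tert-butyldimethylsilyl trifluoromethanesulfonate CC(C)(C)[Si](C)(C)OS(=O)(=O)C(F)(F)F
Why: O-Silylation of the secondary alcohol with the silyl triflate at low temperature is faster than any addition to the acrylate and protects O15 for the rest of the route.

Step 9
Reactants: 18 silyl-protected hexafluoroisopropyl ester
Product: 19 (R)-3-[(tert-butyldimethylsilyl)oxy]-2-methylidenepent-4-ynoic acid
Conditions: LiOH·H2O, THF/MeOH/H2O, 0 °C; then 1 M HCl to pH 4
Reagents that add atoms: lithium hydroxide [Li+].[OH-] (oxygen of the carboxyl OH)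
Why: Saponification of the very labile hexafluoroisopropyl ester and hydroxide-induced cleavage of the alkynyl C–Si bond take place together, while the secondary silyl ether and the carbinol centre (now R only by priority change) are untouched.

Step 10
Reactants: 14 dienyl hydroxymethyl ketone; 19 (R)-3-[(tert-butyldimethylsilyl)oxy]-2-methylidenepent-4-ynoic acid
Product: 20 [(1S,6R)-1-[(1E)-buta-1,3-dien-1-yl]-6-(dimethoxymethyl)-5,5-dimethyl-2-oxocyclohex-3-en-1-yl]methyl (R)-3-[(tert-butyldimethylsilyl)oxy]-2-methylidenepent-4-ynoate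
Conditions: DCC, DMAP (cat.), CH2Cl2, 0 °C to rt
Reagents that add atoms: none
Why: Steglich esterification of the neopentyl primary alcohol with the carbodiimide-activated acid joins diene and dienophile through the future lactone ester without touching either stereocentre.

Step 11
Reactants: 20 dienyl acrylate
Product: 21 tricyclic spiro-lactone (5R,8S,9S,10S,15R) with rings A and C and the 7,20-lactone: 1-oxo-2,11-diene, C6 dimethyl acetal, C8 bearing the (R)-1-(tert-butyldimethylsilyloxy)prop-2-ynyl arm
Conditions: PhMe (0.01 M), BHT (cat.), 180 °C, sealed tube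
Reagents that add atoms: none
Why: Thermal, concerted but asynchronous [4+2] cycloaddition: an intramolecular Diels–Alder reaction of a 1,3,9-decatriene-type dienyl acrylate, whose closest known relatives are ester-tethered triene cyclisations to cyclohexene-fused δ-lactones. Ring C is closed by the cycloaddition itself (new bonds C13–C14 and C8–C9), and the δ-lactone is closed as the tether ring in the fused mode, the only one open to a four-atom tether, which also matches the electronic preference of the 1-alkyl diene (free terminus C13 to the acrylate β-carbon C14). C9 and the quaternary C8 are set relative to each other by the transition state with the tether carbonyl C7 endo and the bulky C15 arm exo, which gives the cis ring fusion (H9 and C15 syn). Both are set relative to C10 by that quaternary centre: the cyclohexene grows on the face of the incipient lactone that carries the flat C1 carbonyl arm of ring A, away from the C5 arm with its acetal and gem-dimethyl flank. The step needs endo and diastereofacial selectivity, secured by the short tether and by C10; C15 is carried through unchanged. The ring A enone does not compete as dienophile, since its link to the diene would demand a four-membered or bridged ring, and BHT with high dilution suppresses polymerisation.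

Step 12
Reactants: 21 tricyclic spiro-lactone
Product: 22 (1S)-1-hydroxy derivative of 21 (allylic alcohol in ring A)
Conditions: NaBH4, CeCl3·7H2O, MeOH, −78 °C
Reagents that add atoms: none
Why: Luche reduction gives 1,2-reduction of the ring A enone only (lactone and alkyne are inert), hydride entering anti to the axial C20 methylene so that mainly the (1S)-alcohol should form; this temporary centre masks the enone against the reductive steps 15 and 16 and is erased in step 18.

Step 13
Reactants: 22 ring A allylic alcohol
Product: 23 1-O-triethylsilyl ether of 22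
Conditions: 2,6-lutidine, CH2Cl2, −78 °C
Reagents that add atoms: triethylsilyl trifluoromethanesulfonate CC[Si](CC)(CC)OS(=O)(=O)C(F)(F)F
Why: O-Silylation of the hindered allylic alcohol with the silyl triflate at −78 °C is fast enough to spare the dimethyl acetal and removes the free hydroxyl that could otherwise take over the lactone acyl group.

Step 14
Reactants: 23 1-O-triethylsilyl ether
Product: 24 13-oxo-11-ene (ring C enone) derived from 23
Conditions: CrO3, 3,5-dimethylpyrazole, CH2Cl2, −20 °C
Reagents that add atoms: chromium trioxide O=[Cr](=O)=O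
Why: Allylic oxidation by the chromium trioxide–3,5-dimethylpyrazole complex converts the unhindered C13 methylene next to C11=C12 into the enone; the other allylic hydrogen of that alkene (C9) is tertiary and buried between two quaternary carbons, and the ring A alkene has only the shielded C1–H.

Step 15
Reactants: 24 ring C enone
Product: 25 13-ketone (11,12-dihydro derivative of 24)
Conditions: Mn(dpm)3 (5 mol %), PhSiH3, i-PrOH, rt, argon
Reagents that add atoms: none
Why: Manganese hydride hydrogen-atom-transfer conjugate reduction acts only on the polarised enone C=C bond (hydrogen atom to C11, then reduction and protonation of the α-keto radical); without an added oxidant the unactivated ring A alkene and the terminal alkyne should not react.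

Step 16
Reactants: 25 13-ketone
Product: 26 tetracycle with the bicyclo[3.2.1]octane: 13-hydroxy-16-methylene, 1-O-triethylsilyl, 15-O-tert-butyldimethylsilyl, C6 dimethyl acetal
Conditions: SmI2, HMPA, t-BuOH, THF, 0 °C to rt
Reagents that add atoms: none
Why: Ketyl–alkyne radical cyclisation: the samarium ketyl of the C13 ketone adds 5-exo-dig to the internal alkyne carbon C16, which the C8–C15 arm can deliver only across the ring C face it occupies, so the bridgehead carbinol C13 (S) and the 16-methylene group form together.

Step 17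
Reactants: 26 tetracyclic bis-silyl ether
Product: 27 1-hydroxy compound (15-O-silyl ether and acetal retained)
Conditions: PPTS (cat.), MeOH, 0 °C
Reagents that add atoms: none
Why: Acid-catalysed methanolysis of silyl ethers removes the triethylsilyl group far faster than the hindered tert-butyldimethylsilyl group at O15, and in methanol the dimethyl acetal is preserved.

Step 18
Reactants: 27 ring A allylic alcohol
Product: 28 1-oxo-2-ene compound (15-O-tert-butyldimethylsilyl, C6 dimethyl acetal)
Conditions: Dess–Martin periodinane, CH2Cl2, 0 °C to rt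
Reagents that add atoms: none
Why: Dess–Martin oxidation of the secondary allylic alcohol restores the ring A enone; the tertiary C13 hydroxyl cannot be oxidised and O15 is still silylated.

Step 19
Reactants: 28 protected precursor
Product: 29 CNP0521079.1 (target)
Conditions: HF (48 % aq.), MeCN, 0 °C to rt
Reagents that add atoms: water O (oxygen of the C6 aldehyde)
Why: Acidic fluoride desilylation and acetal hydrolysis in one operation free the C15 hydroxyl and the C6 aldehyde; the bridgehead tertiary allylic alcohol cannot ionise under these mild conditions and C5 should not epimerise.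

Compound list

1 | 4,4-dimethylcyclohexa-2,5-dien-1-one | O=C1C=CC(C)(C)C=C1 | starting material
2 | potassium vinyltrifluoroborate | C=C[B-](F)(F)F.[K+] | starting material
3 | (R)-4,4-dimethyl-5-vinylcyclohex-2-en-1-one | O=C1C=CC(C)(C)[C@@H](C=C)C1 | intermediate
4 | (S)-2,2-dimethyl-5-oxocyclohex-3-ene-1-carbaldehyde (not isolated) | O=C1C=CC(C)(C)[C@@H](C=O)C1 | intermediate
5 | (S)-5-(dimethoxymethyl)-4,4-dimethylcyclohex-2-en-1-one | O=C1C=CC(C)(C)[C@@H](C(OC)OC)C1 | intermediate
6 | (triisopropylsilyloxy)methyl chloride | CC(C)[Si](OCCl)(C(C)C)C(C)C | starting material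
7 | lithium dienolate of 5 (not isolated) | [Li+].[O-]C1=C[C@H](C(OC)OC)C(C)(C)C=C1 | intermediate
8 | (5S,6R)-5-(dimethoxymethyl)-4,4-dimethyl-6-[(triisopropylsilyloxy)methyl]cyclohex-2-en-1-one | O=C1C=CC(C)(C)[C@@H](C(OC)OC)[C@@H]1CO[Si](C(C)C)(C(C)C)C(C)C | intermediate
9 | (E)-but-2-enal | C/C=C/C=O | starting material
10 | lithium enolate of 8 (not isolated) | [Li+].[O-]C1=C(CO[Si](C(C)C)(C(C)C)C(C)C)[C@H](C(OC)OC)C(C)(C)C=C1 | intermediate
11 | lithium aldolate from 10 and 9, carbinol carbon as epimer mixture (not isolated) | O=C1C=CC(C)(C)[C@@H](C(OC)OC)[C@]1(CO[Si](C(C)C)(C(C)C)C(C)C)C([O-])/C=C/C.[Li+] | intermediate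
12 | methyl (2E)-1-[(1S,6R)-6-(dimethoxymethyl)-5,5-dimethyl-2-oxo-1-[(triisopropylsilyloxy)methyl]cyclohex-3-en-1-yl]but-2-en-1-yl carbonate, epimer mixture at the carbonate-bearing carbon | O=C1C=CC(C)(C)[C@@H](C(OC)OC)[C@]1(CO[Si](C(C)C)(C(C)C)C(C)C)C(OC(=O)OC)/C=C/C | intermediate
13 | (5R,6S)-6-[(1E)-buta-1,3-dien-1-yl]-5-(dimethoxymethyl)-4,4-dimethyl-6-[(triisopropylsilyloxy)methyl]cyclohex-2-en-1-one | O=C1C=CC(C)(C)[C@@H](C(OC)OC)[C@]1(CO[Si](C(C)C)(C(C)C)C(C)C)/C=C/C=C | intermediate
14 | (5R,6S)-6-[(1E)-buta-1,3-dien-1-yl]-5-(dimethoxymethyl)-6-(hydroxymethyl)-4,4-dimethylcyclohex-2-en-1-one | O=C1C=CC(C)(C)[C@@H](C(OC)OC)[C@]1(CO)/C=C/C=C | intermediate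
15 | 3-(trimethylsilyl)prop-2-ynal | C[Si](C)(C)C#CC=O | starting material
16 | 1,1,1,3,3,3-hexafluoropropan-2-yl acrylate | C=CC(=O)OC(C(F)(F)F)C(F)(F)F | starting material
17 | 1,1,1,3,3,3-hexafluoropropan-2-yl (S)-3-hydroxy-2-methylidene-5-(trimethylsilyl)pent-4-ynoate | C=C(C(=O)OC(C(F)(F)F)C(F)(F)F)[C@H](O)C#C[Si](C)(C)C | intermediate
18 | 1,1,1,3,3,3-hexafluoropropan-2-yl (S)-3-[(tert-butyldimethylsilyl)oxy]-2-methylidene-5-(trimethylsilyl)pent-4-ynoate | C=C(C(=O)OC(C(F)(F)F)C(F)(F)F)[C@H](O[Si](C)(C)C(C)(C)C)C#C[Si](C)(C)C | intermediate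
19 | (R)-3-[(tert-butyldimethylsilyl)oxy]-2-methylidenepent-4-ynoic acid | C=C(C(=O)O)[C@H](O[Si](C)(C)C(C)(C)C)C#C | intermediate
20 | [(1S,6R)-1-[(1E)-buta-1,3-dien-1-yl]-6-(dimethoxymethyl)-5,5-dimethyl-2-oxocyclohex-3-en-1-yl]methyl (R)-3-[(tert-butyldimethylsilyl)oxy]-2-methylidenepent-4-ynoate | C#C[C@@H](O[Si](C)(C)C(C)(C)C)C(=C)C(=O)OC[C@@]1(/C=C/C=C)C(=O)C=CC(C)(C)[C@H]1C(OC)OC | intermediate
21 | (5R,8S,9S,10S,15R)-tricyclic spiro-lactone: ring A 1-oxo-2-ene with C6 dimethyl acetal, 7,20-lactone cis-fused to cyclohexene ring C (11-ene), C8 bearing the 1-(tert-butyldimethylsilyloxy)prop-2-ynyl arm | C#C[C@@H](O[Si](C)(C)C(C)(C)C)[C@]23CCC=C[C@H]2[C@]1(COC3=O)C(=O)C=CC(C)(C)[C@H]1C(OC)OC | intermediate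
22 | (1S)-1-hydroxy derivative of 21 | C#C[C@@H](O[Si](C)(C)C(C)(C)C)[C@]23CCC=C[C@H]2[C@]1(COC3=O)[C@@H](O)C=CC(C)(C)[C@H]1C(OC)OC | intermediate
23 | 1-O-triethylsilyl ether of 22 | C#C[C@@H](O[Si](C)(C)C(C)(C)C)[C@]23CCC=C[C@H]2[C@]1(COC3=O)[C@@H](O[Si](CC)(CC)CC)C=CC(C)(C)[C@H]1C(OC)OC | intermediate
24 | 13-oxo-11-ene (ring C enone) of 23 | C#C[C@@H](O[Si](C)(C)C(C)(C)C)[C@]23CC(=O)C=C[C@H]2[C@]1(COC3=O)[C@@H](O[Si](CC)(CC)CC)C=CC(C)(C)[C@H]1C(OC)OC | intermediate
25 | 13-ketone (11,12-dihydro-24) | C#C[C@@H](O[Si](C)(C)C(C)(C)C)[C@]23CC(=O)CC[C@H]2[C@]1(COC3=O)[C@@H](O[Si](CC)(CC)CC)C=CC(C)(C)[C@H]1C(OC)OC | intermediate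
26 | (1S,5R,8S,9S,10S,13S,15R)-tetracycle: 13-hydroxy-16-methylene bicyclo[3.2.1]octane, 1-O-triethylsilyl, 15-O-tert-butyldimethylsilyl, C6 dimethyl acetal, 7,20-lactone | C=C1[C@@H](O[Si](C)(C)C(C)(C)C)[C@]23C[C@@]1(O)CC[C@H]2[C@]1(COC3=O)[C@@H](O[Si](CC)(CC)CC)C=CC(C)(C)[C@H]1C(OC)OC | intermediate
27 | 1-hydroxy compound from 26 | C=C1[C@@H](O[Si](C)(C)C(C)(C)C)[C@]23C[C@@]1(O)CC[C@H]2[C@]1(COC3=O)[C@@H](O)C=CC(C)(C)[C@H]1C(OC)OC | intermediate
28 | (5R,8S,9S,10S,13S,15R)-1-oxo-2-ene, 15-O-tert-butyldimethylsilyl ether, C6 dimethyl acetal of the target | C=C1[C@@H](O[Si](C)(C)C(C)(C)C)[C@]23C[C@@]1(O)CC[C@H]2[C@]1(COC3=O)C(=O)C=CC(C)(C)[C@H]1C(OC)OC | intermediate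
29 | CNP0521079.1, (5R,8S,9S,10S,13S,15R) | C=C1[C@@H](O)[C@]23C[C@@]1(O)CC[C@H]2[C@]1(COC3=O)C(=O)C=CC(C)(C)[C@H]1C=O | target

Total step count: 19 (16 on the main line, 3 for acid 19).
Longest linear sequence: 16 steps (steps 1–6 and 10–19).

Steps most likely to fail

Step 11. The ester tether may resist the s-cis conformation that the fused transition state needs, so that the triene polymerises or decomposes before it cyclises. The exo-tether transition state, or a mismatch with the C15 centre, may also give the trans-fused or the facially wrong lactone. Fallback: the cycloaddition is run between two molecules and the lactone is closed afterwards. It sets out from 13 (with 18) and comes back at 21. Diene 13 and acrylate 18 are combined under high pressure (12 kbar, CH2Cl2, 40 °C; ortho regiochemistry, ester endo) to give the cyclohexene hexafluoroisopropyl ester F1. HF·pyridine in THF/pyridine removes the primary triisopropylsilyl ether and the freed C20 hydroxyl closes onto the activated ester to give the trimethylsilylalkyne lactone F2. K2CO3 in MeOH at 0 °C removes the alkynyl silyl group and gives 21.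

Step 14. The chromium reagent may also attack the C1–H of the allylic silyl ether or the propargylic C15–H, or deliver oxygen to the other end of the allyl system (transposed enone). Fallback: oxygen is brought to C13 by an ene/[2,3]-sigmatropic sequence. It sets out from 23 and comes back at 24. SeO2 (cat.) with t-BuOOH in CH2Cl2 abstracts hydrogen from the unhindered C13 methylene and returns the double bond to C11=C12, giving the C13 allylic alcohol F3 (either epimer). Dess–Martin oxidation of F3 gives 24.

Step 4. The aldolate at the congested quaternary centre may revert (retro-aldol), or the β-silyloxy enolate may eliminate silyloxide before it is trapped. Fallback: C9 is introduced by irreversible SN2 alkylation. It sets out from 8 and comes back at 13, bypassing 12. The potassium enolate of 8 (KHMDS, THF, −78 °C) with excess (E)-1,4-dibromobut-2-ene gives the allylic bromide F4, again with the electrophile anti to the C5 acetal. 1,4-Dehydrobromination with DBU (PhMe, 80 °C) gives diene 13.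

Further compounds

F1 | step 11 | 1,1,1,3,3,3-hexafluoropropan-2-yl ester of the intermolecular Diels–Alder adduct (cyclohexene with C8 ester and silylated arm, C20 triisopropylsilyl ether) | C[Si](C)(C)C#C[C@@H](O[Si](C)(C)C(C)(C)C)[C@]3(C(=O)OC(C(F)(F)F)C(F)(F)F)CCC=C[C@H]3[C@]1(CO[Si](C(C)C)(C(C)C)C(C)C)C(=O)C=CC(C)(C)[C@H]1C(OC)OC
F2 | step 11 | C17-trimethylsilyl derivative of lactone 21 | C[Si](C)(C)C#C[C@@H](O[Si](C)(C)C(C)(C)C)[C@]23CCC=C[C@H]2[C@]1(COC3=O)C(=O)C=CC(C)(C)[C@H]1C(OC)OC
F3 | step 14 | 13-hydroxy-11-ene derivative of 23 (C13 epimer mixture) | C#C[C@@H](O[Si](C)(C)C(C)(C)C)[C@]23CC(O)C=C[C@H]2[C@]1(COC3=O)[C@@H](O[Si](CC)(CC)CC)C=CC(C)(C)[C@H]1C(OC)OC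
F4 | step 4 | (5R,6S)-6-[(2E)-4-bromobut-2-en-1-yl]-5-(dimethoxymethyl)-4,4-dimethyl-6-[(triisopropylsilyloxy)methyl]cyclohex-2-en-1-one | O=C1C=CC(C)(C)[C@@H](C(OC)OC)[C@]1(CO[Si](C(C)C)(C(C)C)C(C)C)C/C=C/CBr
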